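A small charge of L, 0.00100 M in the midnight run, turns J into Z in a closed, stirred flask, and each Z made is one J gone. The spring run differs from the midnight run by the Z charged at the start.

| flask | J | L | Z | time |
|---|---|---|---|---|
| midnight | 0.500 M | 0.00100 M |  |  |
| autumn | 0.200 M | 0.00100 M |  |  |
| dusk | 0.500 M | 0.00200 M |  |  |
| winter | 1.50 M | 0.00100 M |  |  |
| spring | 0.500 M | 0.00100 M | 0.150 M | 31 min |

| run | time / min | [Z] / M |
|---|---|---|
| midnight run | 2.4 | 0.0267 |
| midnight run | 7.2 | 0.0740 |
| midnight run | 14 | 0.1354 |
| midnight run | 22 | 0.2059 |
| midnight run | 31 | 0.2620 |
| autumn run | 2.4 | 0.0106 |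
| autumn run | 7.2 | 0.0385 |
| autumn run | 14 | 0.0659 |
| autumn run | 22 | 0.0907 |
| autumn run | 31 | 0.1217 |
| dusk run | 2.4 | 0.0397 |
| dusk run | 7.2 | 0.1165 |
| dusk run | 14 | 0.2062 |
| dusk run | 22 | 0.2908 |
| dusk run | 31 | 0.3633 |
| winter run | 2.4 | 0.0582 |
| winter run | 7.2 | 0.1607 |
| winter run | 14 | 0.3038 |
| winter run | 22 | 0.4591 |
| winter run | 31 | 0.6179 |

(scatter of a reading: 0.002 M)

1. the power of [L] that the first rate follows, about the charge of the midnight run; measure it at two percent of J made into Z
2. the power of [J] that the first rate follows, about the charge of the midnight run; measure it at two percent of J made into Z (one fixed amount of Z, the same in the runs compared)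
3. the autumn run starts with 0.300 M less of J than the midnight run, and with no Z. Compared where both hold the same amount of J, once fifteen percent of what the autumn run was charged with has turned into Z, is the autumn run faster, slower or alike (within a tenth)?
4. Z in the spring run at 31 min, as a share of the J charged

- Overall: J -> Z, with L as catalyst.
- Constant volume, constant temperature.
- A reading of a species includes what of it is bound.
- An order is taken over about fifteen percent of the charge, up and down.
- A share of Z counts the Z that was charged too.

**What do you follow in these runs?**

The fraction f of the charged J that is left, which is what the Z made leaves over. In the midnight run at 31 min, f is 0.476. So τ, the apparent first-order time constant of J, which is the time divided by ln(1/f), is 41.8 min.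

**And the spring run?**

It has the J and L of the midnight run and is asked at the same time. If the charged Z does nothing, f there is again exp(−t/τ). The share is then the charged Z over the charged J plus the part of J turned, 82.4 %, which means 0.412 M of Z.

**That rests on Z doing nothing. What shows it?**

I look at the winter run, which ends with 0.6179 M of Z, more than the spring run should hold. Its τ is 61.9 min at 14 min and 58.4 min at 31 min, so it shortens as Z builds up, and no lengthening shows in these readings. I keep the τ of the midnight run for the spring run.

**Can τ go past the last reading?**

A little, since it drifts. For the winter run, τ times ln(2) is 40.5 min, and that is when Z made should reach half of the charge.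

The forecast gives 0.68 for the order in L, 0.78 for the order in J, alike for the comparison and 82.4 % for the share, holding that “Z appears inert”.

The flask gives 0.77, 0.74, alike and 82.8 %.

    2 L ⇌ L2, settled at all times (3410 M⁻¹)
    L + J → Z + L (129.6 M⁻¹ min⁻¹)
    2 J ⇌ J2, settled at all times (0.9820 M⁻¹)
    L + Yx → Gy

The spring run's share means f is 0.472 and τ is 41.3 min, against 41.8 min from the midnight run. The winter run reaches its mark at 39.8 min, against the 40.5 min reckoned. In the spring run, the tying up of 2 J as J2 holds the share down: without that tying up, the share rises from 82.8 % to 96.7 %, and τ falls to 28.2 min.

The numbers in the tables were generated by integration on assumed constants.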